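Keep the flask sealed and stirred, and do not lower its charge of 0.50 M of X.

| setting | Wednesday's | Friday's | flask |
|---|---|---|---|
| X | 0.34 M | 0.75 M | 0.50 M |
| remark | run made earlier | run made earlier |  |
| time |  |  | 30 h |

| run | time / h | Z / % | E / % |
|---|---|---|---|
| Wednesday's | 10.0 | 90.0 | 7.7 |
| Wednesday's | 20.0 | 85.8 | 10.1 |
| Wednesday's | 25.0 | 86.0 | 10.7 |
| Wednesday's | 40.0 | 83.7 | 12.6 |
| Friday's | 5.00 | 27.8 | 1.8 |
| Friday's | 12.0 | 71.4 | 5.3 |
| Friday's | 25.0 | 92.9 | 5.4 |
| Friday's | 40.0 | 92.8 | 6.4 |

(scatter of a reading: 0.5 percentage points)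

- at the start none of X is in solution
- a reading or a percentage of Z counts all its forms, free or not

- share of Z in Z plus E at 25 min
- share of Z in Z plus E at 3.0 h
- share of Z in Z plus E at 30 h

1. In the flask: solid X, none of it in solution at the start, going over to Z and some E.
2. The quantity to carry is the E load: E's fraction of the charge times the charge. Averaged over the readings at 25.0 h and 40.0 h, which bracket 30 h, it is 0.0419 M.
3. Friday's charge is 2.21 times Wednesday's, yet at 40.0 h the loads read 0.0480 M and 0.0428 M.
4. Own reckoning for this flask at 30 h: the load over the charge gives E at 8.39%. Z plus E averages 97.6% in those readings, so the share of Z in Z plus E (the selectivity) comes to 91.4%.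
5. Do not lower the charge: at 40.0 h Wednesday's smaller charge shows the higher E fraction.

The forecast gives 93%, 93.5% and 91.7%, holding late E “independent of charge”. Its last figure stands 0.30 percentage points above the own reckoning.

The flask gives 96.0%, 94.1% and 91.5%.

    G → L (k = 8.50 × 10⁻⁴ s⁻¹)
    L ⇌ Z (K = 14.0, k = 0.00200 s⁻¹)
    L ⇌ E (K = 4.60, k = 7.80 × 10⁻⁵ s⁻¹)
    G → J (k = 1.30 × 10⁻⁶ s⁻¹)
    D ⇌ Z, rate k5*(cs5 - [Z]) while solid is left; crystals form when [Z] > cs5 (solubility = 0.140 M, k = 0.0590 s⁻¹)
    X ⇌ G, rate k6*(cs6 - [G]) while solid is left; crystals form when [G] > cs6 (solubility = 19.0 mM, k = 0.00470 s⁻¹)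

At 30.0 h this flask holds E at 8.32% of its charge, a load of 0.0416 M, against the 8.39% reckoned. The share parts from the forecast's 91.7% in the neighbour flask, whose charge is smaller. The neighbour flask, with 0.20 M of X, is reckoned at 20.9% E from the carried load. It holds 19.3% E, a load of 0.0386 M, and 75.6% Z. Its share of Z in Z plus E at 30.0 h is 79.6%.

The runs were computed with made-up constants; the scatter is artificial.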